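## Analysis of the target

The target is a 2,3-dihydro-1-benzofuran (O1, C2, C3, C3a, C4 to C7, C7a; the benzo ring is ring A). It carries a 4-hydroxyphenyl group (ring B) on C2, a 2,4-dihydroxybenzoyl group (ring C) on C3 and, on C5 para to O1, a 3-(2,4-dihydroxyphenyl)-3-oxopropyl arm (ring D), so ring A and ring D form a dihydrochalcone. The two stereocentres, C2 and C3, are both S, which puts ring B and the aroyl group on opposite faces of the five-membered ring (2,3-trans), the more stable arrangement. C3–H is benzylic, alpha to an aryl ketone and beta to O1, so C3 epimerises easily and, in the worst case, the ring opens by loss of the ring A phenoxide. C2–O1 is a benzylic ether para to the ring B oxygen, so once ring B is a free phenol, acid or base can break this bond through a para-quinone methide; there are also five phenols and two ortho-hydroxyaryl ketones. The difficulty is to fix the absolute configuration at C2 by a process that does not depend on the labile C3 centre, and to attach two electron-rich aryl ketones without strongly Lewis acidic conditions that would ionise C2–O1. The strategy rests on O1 being an aryl alkyl ether oxygen: with the O1–C7a bond opened in thought, C2 is a secondary benzylic carbinol beta to the C3 carbonyl, the pattern of a syn aldol between an arylacetyl unit (ring A, C3 and the carbonyl carbon) and a ring B benzaldehyde (C2). A bromine on C7a then closes the ring, and a chlorine on C5, para to it, holds the place of the arm.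

## Retrosynthetic reasoning

**22 from 21.** The five phenols are released last from the pentakis(methoxymethyl) ether 21. The acetal protecting groups are needed because free phenols would quench the organomagnesium reagent and would be arylated or deprotonated in the palladium steps. A masked ring B oxygen also blocks the quinone methide opening of C2–O1 until the end. The forward step must cleave five aryl acetals under acid mild enough to leave C2–O1 and C3 alone.

**21 from 16 and 19.** The C5–CH2 bond of the arm is cut. Cutting here, and not at the arm carbonyl, lets the whole three-carbon aryl ketone unit arrive as the allylic alcohol 19. A Mizoroki–Heck reaction with an allylic alcohol moves the double bond into the carbinol and so gives, through enol 20, the saturated ketone directly, without a separate reduction. The handle on ring A is the C5 chlorine of 16, which has passed through all earlier steps unchanged. The forward step must activate an electron-rich aryl chloride and eliminate hydride toward the carbinol, without enolising C3. Alcohol 19 comes from the Grignard reagent 14 and acrolein 17 by way of the magnesium alkoxide 18.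

**16 from 11 and 14.** The bond between the C3 carbonyl and ring C is cut. This avoids a Friedel–Crafts acylation next to an ionisable benzylic ether. The N-methoxy-N-methylamide 11 stops the addition of 14 at the chelate 15 and so at the ketone. The forward step needs addition to be faster than deprotonation at C3. Reagent 14 is made once, from bromide 13 and magnesium, and one batch of it serves both for 16 and for 19.

**11 from 10 (key disconnection).** The O1–C7a bond is cut. This is the only ring bond whose formation touches neither stereocentre, so both can be set beforehand in an open chain, where auxiliary control is reliable. Cutting O1–C2 instead would mean a substitution at a benzylic centre that ionises easily. Cutting C2–C3 would mean setting two centres on the ring at once. The forward step is an intramolecular palladium-catalysed aryl etherification of the secondary alcohol 10. It must select C–Br over C–Cl and must not oxidise or fragment the β-hydroxy amide.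

**10 from 9, and 9 from 4 and 6.** The C2–C3 bond is the aldol bond. The imide 4 gives the boron enolate 7, which adds to aldehyde 6 to give aldolate 8 and, after work-up, the syn adduct 9. Both stereocentres come from this one step. In the zigzag drawing of a syn aldol, the aryl group on the alpha-carbon and the hydroxyl are on the same side, so they can join into the ring, while the carbonyl group and ring B, which are anti, end up trans. The (S)-configured auxiliary gives the (2S,3S) adduct, which maps onto (2S,3S) in the target. Exchange of the auxiliary in 9 for the N-methoxy-N-methylamide gives 10. The amide is preferred to a ketone at this stage because it enolises far less readily.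

**Building blocks.** Imide 4 comes from acid 1 and auxiliary 2 through the mixed anhydride 3. Acid 1 already has bromine and chlorine para to each other, which become O1 and the C5 arm. Aldehyde 6 comes from 5, and bromide 13 from 12, by etherification of the phenols.

## Alternatives that were turned down

**Alternative 1:** Both aryl–carbonyl bonds (C3 carbonyl to ring C, arm carbonyl to ring D) are cut at once. In the forward step BF3·OEt2 makes the two carboxyl groups of diacid A2 each acylate C4 of a molecule of resorcinol A3, giving A1, the target with a pivalate on the ring B oxygen.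
- For: two ketones form in one operation, the nucleophile needs no protection, and only one protecting group remains to be removed. In endgame step count this is better than steps 6 to 11 of the chosen route.
- Against: it builds neither the ring nor a stereocentre, so A2 must still be made enantiopure, most likely by an aldol and etherification sequence like the one chosen, plus a propanoic acid arm. The C3 carboxyl is secondary and flanked by ring A and C2. Its activated form can lose the C3 proton to a ketene, and the arm acid is expected to react much faster, so the reaction may stop after one acylation. Hot BF3·OEt2 is also the kind of condition under which the benzylic C2–O1 bond ionises, even with ring B attenuated as its pivalate, and the pivalate can migrate.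
- Comparison: the chosen route forms the C3 ketone from amide 11 with a nucleophile at or below room temperature, and pays for this with protecting group steps.

**Alternative 2:** The C2–C3 bond is cut. The diazoketone A5 is treated with dirhodium tetrakis[N-phthaloyl-tert-leucinate], Rh2(PTTL)4 (the enantiomer that delivers 2S). The rhodium carbenoid at C3 inserts into a C–H bond of the aryloxy-CH2 group, closing the ring, and DBU then moves C3 to the trans arrangement to give A4.
- For: the stereocentre is set by a catalyst and not by a stoichiometric auxiliary, and ring and C2 form in one step. The silyl ethers come off with fluoride and not acid, and the C5 bromide of A4 is a better Heck partner than the chloride of 16. On these points it is as strong as or stronger than the chosen route.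
- Against: high enantiocontrol in this kind of insertion is established for aryldiazoacetates. With an aroyl group on the carbenoid carbon, Wolff rearrangement and attack on the electron-rich silyloxyaryl ring compete, and the selectivity is hard to predict. The enantiomeric purity rests on C2 alone and must survive DBU with the ketone already at C3, exactly where ring opening by β-elimination threatens.
- Comparison: the chosen route sets both centres with a predictable auxiliary and applies base only at the amide oxidation level.

**Alternative 3:** The O1–C2 bond is cut along the biosynthetic line. The chiral phosphoric acid TRIP, whose enantiomer is selected for the drawn configuration of A6, converts the alpha-aryl chalcone A7 into its para-quinone methide enol and guides the ring A phenol onto the methide carbon, giving A6 with the ring B phenol free.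
- For: it is the shortest and most convergent plan, it is catalytic, and ring and both centres form in one step. In step economy it beats the chosen route.
- Against: the quinone methide tautomer is a minor, high-energy species and the closure is reversible, so the same acid can reopen A6 and erode its enantiomeric purity through achiral A7. C3 is set in a separate enol protonation. No close model exists for catalyst control of this intramolecular addition on an alpha-aryl chalcone. The later acidic removal of the acetals would take place with the ring B phenol already free.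
- Comparison: the chosen route is longer, but it fixes C2 irreversibly in an aldol and keeps ring B masked until the last step.

Key step: step 5

## Route

Step 1
Reactants: 1 2-(2-bromo-5-chlorophenyl)acetic acid; 2 (4S)-4-benzyl-1,3-oxazolidin-2-one
Product: 4 (4S)-4-benzyl-3-[2-(2-bromo-5-chlorophenyl)acetyl]-1,3-oxazolidin-2-one, via mixed pivalic anhydride 3 (not isolated)
Conditions: PivCl, Et3N, THF, −20 °C; then LiCl, 2, −20 °C → rt
Reagents that add atoms: none
Why: N-acylation of the oxazolidinone through a mixed pivalic anhydride with Et3N/LiCl activation; the tert-butyl group shields the pivaloyl carbonyl, so the auxiliary nitrogen attacks the arylacetyl carbonyl, and the mild base avoids the ketene formation that an arylacetyl chloride with strong base would risk. No stereocentre is formed.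

Step 2
Reactants: 5 4-hydroxybenzaldehyde
Product: 6 4-(methoxymethoxy)benzaldehyde
Conditions: MOMCl, i-Pr2NEt, CH2Cl2, 0 °C → rt
Reagents that add atoms: chloromethyl methyl ether, COCCl
Why: Williamson-type O-alkylation of the phenol; the methoxymethyl ether tolerates Bu2BOTf at low temperature, AlMe3, carbonate, organomagnesium reagents and the Heck base, and keeps ring B from acting as a quinone methide donor until the end.

Step 3
Reactants: 4 (4S)-4-benzyl-3-[2-(2-bromo-5-chlorophenyl)acetyl]-1,3-oxazolidin-2-one; 6 4-(methoxymethoxy)benzaldehyde
Product: 9 (4S)-4-benzyl-3-[(2S,3S)-2-(2-bromo-5-chlorophenyl)-3-hydroxy-3-[4-(methoxymethoxy)phenyl]propanoyl]-1,3-oxazolidin-2-one, via dibutylboron Z-enolate 7 (not isolated), via dibutylboron aldolate 8 (not isolated)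
Conditions: Bu2BOTf, i-Pr2NEt, CH2Cl2, 0 °C; 6, −78 → 0 °C; then pH 7 buffer, MeOH, 30% H2O2, 0 °C
Reagents that add atoms: none
Why: Evans syn-aldol reaction: Bu2BOTf and i-Pr2NEt give the Z-boron enolate 7, which adds to 6 through a chair Zimmerman–Traxler transition state with the aldehyde aryl group equatorial, giving the 2,3-syn relationship. With the two imide carbonyl dipoles opposed, the benzyl group of the (S)-auxiliary blocks one enolate face, so both new centres should form as (2S,3S), the same sense as in the propionyl case. Peroxide work-up at 0 °C cleaves the boron aldolate 8 before retro-aldol can set in.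

Step 4
Reactants: 9 (4S)-4-benzyl-3-[(2S,3S)-2-(2-bromo-5-chlorophenyl)-3-hydroxy-3-[4-(methoxymethoxy)phenyl]propanoyl]-1,3-oxazolidin-2-one
Product: 10 (2S,3S)-2-(2-bromo-5-chlorophenyl)-3-hydroxy-N-methoxy-N-methyl-3-[4-(methoxymethoxy)phenyl]propanamide
Conditions: MeNH(OMe)·HCl, AlMe3, CH2Cl2, −20 → 0 °C; aq. potassium sodium tartrate
Reagents that add atoms: N,O-dimethylhydroxylamine hydrochloride, CNOC.Cl
Why: Aluminium amide transamination of a β-hydroxy imide to the Weinreb amide; the free hydroxyl binds aluminium and delivers the amide nitrogen to the exocyclic carbonyl, which is why this exchange runs on aldol adducts at or below 0 °C. Neither stereocentre is touched and auxiliary 2 is recovered.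

Step 5
Reactants: 10 (2S,3S)-2-(2-bromo-5-chlorophenyl)-3-hydroxy-N-methoxy-N-methyl-3-[4-(methoxymethoxy)phenyl]propanamide
Product: 11 (2S,3S)-5-chloro-N-methoxy-N-methyl-2-[4-(methoxymethoxy)phenyl]-2,3-dihydro-1-benzofuran-3-carboxamide
Conditions: Pd(OAc)2 (cat.), rac-2-(di-tert-butylphosphino)-1,1'-binaphthyl (cat.), Cs2CO3, toluene, 65 °C
Reagents that add atoms: none
Why: Pd(OAc)2 is reduced by the phosphine to a zerovalent palladium species that inserts into the C–Br bond of 10; Cs2CO3 deprotonates the palladium-bound hydroxyl to a six-membered aryl(alkoxo)palladium chelate, and C–O reductive elimination forms O1–C7a. The closest known reaction type is the intramolecular Buchwald–Hartwig etherification of 2-(2-halophenyl)ethanol-type secondary alcohols with di-tert-butyl(biaryl)phosphines, which gives 2-substituted 2,3-dihydrobenzofurans. The five-membered ring closes by reductive elimination from the six-membered palladacycle, formally a 5-exo attack of oxygen on the aromatic carbon. No stereocentre is created: the carbinol C–O bond is never broken and C3 is not involved, so the (2S,3S) syn-aldol array becomes the 2,3-trans ring, and if C3 epimerised under carbonate, trans would still be the thermodynamic outcome. The step needs C–Br to react before C–Cl; this is secured by the weaker C–Br bond, the moderate temperature and the fact that only the palladium species at C7a has a tethered alkoxide, and the chlorine of 11 ends up para to an ether oxygen and is deactivated further. It also needs reductive elimination to beat β-hydride elimination from the benzylic alkoxide, which the bulky electron-rich phosphine and the chelate geometry favour. Carrying C3 as an N-methoxy-N-methylamide and not a ketone limits retro-aldol cleavage, enolate O-arylation to a benzofuran and alpha-epimerisation.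

Step 6
Reactants: 12 4-bromobenzene-1,3-diol
Product: 13 1-bromo-2,4-bis(methoxymethoxy)benzene
Conditions: MOMCl, i-Pr2NEt, CH2Cl2, 0 °C → rt
Reagents that add atoms: chloromethyl methyl ether, COCCl
Why: Double Williamson-type O-alkylation of the phenols; the ortho methoxymethoxy group later stabilises the aryl Grignard reagent by chelation and comes off together with the other acetals.

Step 7
Reactants: 13 1-bromo-2,4-bis(methoxymethoxy)benzene
Product: 14 [2,4-bis(methoxymethoxy)phenyl]magnesium bromide (titrated THF solution, kept under argon)
Conditions: Mg turnings (activated with cat. I2), THF, 40 °C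
Reagents that add atoms: magnesium, [Mg]
Why: Grignard reagent formation by insertion of magnesium into the aryl C–Br bond; the acetals are inert to the reagent and the ortho methoxymethoxy oxygen coordinates magnesium. One titrated batch is divided between steps 8 and 9.

Step 8
Reactants: 11 (2S,3S)-5-chloro-N-methoxy-N-methyl-2-[4-(methoxymethoxy)phenyl]-2,3-dihydro-1-benzofuran-3-carboxamide; 14 [2,4-bis(methoxymethoxy)phenyl]magnesium bromide
Product: 16 [2,4-bis(methoxymethoxy)phenyl][(2S,3S)-5-chloro-2-[4-(methoxymethoxy)phenyl]-2,3-dihydro-1-benzofuran-3-yl]methanone, via magnesium hemiaminal chelate 15 (not isolated)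
Conditions: 14 (THF solution), 11, THF, 0 °C → rt; water buffered with NH4Cl
Reagents that add atoms: none
Why: Weinreb ketone synthesis: 14 adds to the N-methoxy-N-methylamide to form the five-membered magnesium chelate 15, which does not collapse until work-up, so the reaction stops at the ketone. The Grignard reagent is chosen over the aryllithium because it is less basic toward C3–H. C2 is not involved, and C3, should it epimerise, returns to the more stable trans arrangement.

Step 9
Reactants: 14 [2,4-bis(methoxymethoxy)phenyl]magnesium bromide; 17 acrolein (prop-2-enal)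
Product: 19 1-[2,4-bis(methoxymethoxy)phenyl]prop-2-en-1-ol (racemic), via bromomagnesium alkoxide 18 (not isolated)
Conditions: 14 (THF solution), 17, THF, −78 → 0 °C; water buffered with NH4Cl
Reagents that add atoms: none
Why: 1,2-Addition of the aryl Grignard reagent to the aldehyde carbon of acrolein at low temperature gives the magnesium alkoxide 18, which is protonated on work-up; the carbinol centre forms racemic, which does not matter because it becomes the arm carbonyl in step 10.

Step 10
Reactants: 16 [2,4-bis(methoxymethoxy)phenyl][(2S,3S)-5-chloro-2-[4-(methoxymethoxy)phenyl]-2,3-dihydro-1-benzofuran-3-yl]methanone; 19 1-[2,4-bis(methoxymethoxy)phenyl]prop-2-en-1-ol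
Product: 21 1-[2,4-bis(methoxymethoxy)phenyl]-3-[(2S,3S)-3-[2,4-bis(methoxymethoxy)benzoyl]-2-[4-(methoxymethoxy)phenyl]-2,3-dihydro-1-benzofuran-5-yl]propan-1-one, via enol 20 (not isolated)
Conditions: Pd2(dba)3 (cat.), P(t-Bu)3 (cat.), Cy2NMe, 1,4-dioxane, 100 °C
Reagents that add atoms: none
Why: Mizoroki–Heck reaction of an aryl chloride with a secondary allylic alcohol: zerovalent palladium bearing P(t-Bu)3 inserts into the C5–Cl bond, the aryl group adds to the terminal alkene carbon, and β-hydride elimination toward the carbinol C–H gives enol 20, which tautomerises to the saturated ketone. The three-carbon arm and its carbonyl thus arrive in one step with no new stereocentre, and the hindered amine Cy2NMe is a weak enough base to leave C3 alone.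

Step 11
Reactants: 21 1-[2,4-bis(methoxymethoxy)phenyl]-3-[(2S,3S)-3-[2,4-bis(methoxymethoxy)benzoyl]-2-[4-(methoxymethoxy)phenyl]-2,3-dihydro-1-benzofuran-5-yl]propan-1-one
Product: 22 3-[(2S,3S)-3-(2,4-dihydroxybenzoyl)-2-(4-hydroxyphenyl)-2,3-dihydro-1-benzofuran-5-yl]-1-(2,4-dihydroxyphenyl)propan-1-one
Conditions: 3 M aq. HCl, MeOH, 40 °C
Reagents that add atoms: none
Why: Acid-catalysed acetal exchange of the five methoxymethyl ethers with methanol; the C3 acyl group destabilises positive charge at C2 and so slows ionisation of C2–O1, and the low temperature should keep the trans (2S,3S) centres intact.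

## Compound list

1 | 2-(2-bromo-5-chlorophenyl)acetic acid | OC(=O)Cc1cc(Cl)ccc1Br | starting material
2 | (4S)-4-benzyl-1,3-oxazolidin-2-one | O=C1N[C@@H](Cc2ccccc2)CO1 | starting material
3 | 2-(2-bromo-5-chlorophenyl)acetic pivalic anhydride | CC(C)(C)C(=O)OC(=O)Cc1cc(Cl)ccc1Br | intermediate
4 | (4S)-4-benzyl-3-[2-(2-bromo-5-chlorophenyl)acetyl]-1,3-oxazolidin-2-one | O=C(Cc1cc(Cl)ccc1Br)N1[C@@H](Cc2ccccc2)COC1=O | intermediate
5 | 4-hydroxybenzaldehyde | O=Cc1ccc(O)cc1 | starting material
6 | 4-(methoxymethoxy)benzaldehyde | O=Cc1ccc(OCOC)cc1 | intermediate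
7 | dibutylboron (Z)-enolate of 4 | CCCCB(CCCC)O/C(=C\c1cc(Cl)ccc1Br)N1[C@@H](Cc2ccccc2)COC1=O | intermediate
8 | O-dibutylboryl derivative of aldol adduct 9 (boron aldolate) | Clc1ccc(Br)c(c1)[C@H](C(=O)N1[C@@H](Cc2ccccc2)COC1=O)[C@@H](c1ccc(OCOC)cc1)OB(CCCC)CCCC | intermediate
9 | (4S)-4-benzyl-3-[(2S,3S)-2-(2-bromo-5-chlorophenyl)-3-hydroxy-3-[4-(methoxymethoxy)phenyl]propanoyl]-1,3-oxazolidin-2-one | Clc1ccc(Br)c(c1)[C@H](C(=O)N1[C@@H](Cc2ccccc2)COC1=O)[C@@H](c1ccc(OCOC)cc1)O | intermediate
10 | (2S,3S)-2-(2-bromo-5-chlorophenyl)-3-hydroxy-N-methoxy-N-methyl-3-[4-(methoxymethoxy)phenyl]propanamide | Clc1ccc(Br)c(c1)[C@H](C(=O)N(C)OC)[C@@H](c1ccc(OCOC)cc1)O | intermediate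
11 | (2S,3S)-5-chloro-N-methoxy-N-methyl-2-[4-(methoxymethoxy)phenyl]-2,3-dihydro-1-benzofuran-3-carboxamide | Clc1ccc2c(c1)[C@H](C(=O)N(C)OC)[C@@H](c1ccc(OCOC)cc1)O2 | intermediate
12 | 4-bromobenzene-1,3-diol (4-bromoresorcinol) | Oc1ccc(Br)c(O)c1 | starting material
13 | 1-bromo-2,4-bis(methoxymethoxy)benzene | COCOc1ccc(Br)c(OCOC)c1 | intermediate
14 | [2,4-bis(methoxymethoxy)phenyl]magnesium bromide | COCOc1ccc([Mg]Br)c(OCOC)c1 | intermediate
15 | bromomagnesium alkoxide of the tetrahedral N-methoxy-N-methyl hemiaminal from 11 and 14 (configuration at the hemiaminal carbon undefined) | Clc1ccc2c(c1)[C@H](C(O[Mg]Br)(N(C)OC)c1ccc(OCOC)cc1OCOC)[C@@H](c1ccc(OCOC)cc1)O2 | intermediate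
16 | [2,4-bis(methoxymethoxy)phenyl][(2S,3S)-5-chloro-2-[4-(methoxymethoxy)phenyl]-2,3-dihydro-1-benzofuran-3-yl]methanone | Clc1ccc2c(c1)[C@H](C(=O)c1ccc(OCOC)cc1OCOC)[C@@H](c1ccc(OCOC)cc1)O2 | intermediate
17 | acrolein (prop-2-enal) | C=CC=O | starting material
18 | bromomagnesium 1-[2,4-bis(methoxymethoxy)phenyl]prop-2-en-1-olate (racemic) | C=CC(O[Mg]Br)c1ccc(OCOC)cc1OCOC | intermediate
19 | 1-[2,4-bis(methoxymethoxy)phenyl]prop-2-en-1-ol (racemic) | C=CC(O)c1ccc(OCOC)cc1OCOC | intermediate
20 | 1-[2,4-bis(methoxymethoxy)phenyl]-3-[(2S,3S)-3-[2,4-bis(methoxymethoxy)benzoyl]-2-[4-(methoxymethoxy)phenyl]-2,3-dihydro-1-benzofuran-5-yl]prop-1-en-1-ol (enol, alkene geometry undefined) | OC(=CCc1ccc2c(c1)[C@H](C(=O)c1ccc(OCOC)cc1OCOC)[C@@H](c1ccc(OCOC)cc1)O2)c1ccc(OCOC)cc1OCOC | intermediate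
21 | 1-[2,4-bis(methoxymethoxy)phenyl]-3-[(2S,3S)-3-[2,4-bis(methoxymethoxy)benzoyl]-2-[4-(methoxymethoxy)phenyl]-2,3-dihydro-1-benzofuran-5-yl]propan-1-one | O=C(CCc1ccc2c(c1)[C@H](C(=O)c1ccc(OCOC)cc1OCOC)[C@@H](c1ccc(OCOC)cc1)O2)c1ccc(OCOC)cc1OCOC | intermediate
22 | 3-[(2S,3S)-3-(2,4-dihydroxybenzoyl)-2-(4-hydroxyphenyl)-2,3-dihydro-1-benzofuran-5-yl]-1-(2,4-dihydroxyphenyl)propan-1-one | O=C(CCc1ccc2c(c1)[C@H](C(=O)c1ccc(O)cc1O)[C@@H](c1ccc(O)cc1)O2)c1ccc(O)cc1O | target

## Step count and least certain steps

Total: 11 steps. Longest linear sequence: 7 steps (steps 1, 3, 4, 5, 8, 10, 11). Steps 2, 6, 7 and 9 prepare the side components.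

**Step 5 (key step).** The most likely failure is retro-aldol fragmentation of the caesium alkoxide of 10 into aldehyde 6 and the aryl-stabilised amide enolate, together with alpha-epimerisation before closure, because the substrate is a β-hydroxy carbonyl compound with an acidic benzylic alpha-proton. Second in likelihood is β-hydride elimination from the benzylic palladium alkoxide, which would give the β-keto amide and loss of bromine. The fallback removes the carbonyl during the ring closure. It sets out from 9. LiBH4 in THF/MeOH at 0 °C cleaves the auxiliary reductively to (1S,2R)-2-(2-bromo-5-chlorophenyl)-1-[4-(methoxymethoxy)phenyl]propane-1,3-diol F1. Both hydroxyls of F1 could close a five-membered ring, so the primary one is silylated (TBSCl, imidazole, CH2Cl2) to (1S,2R)-2-(2-bromo-5-chlorophenyl)-3-[(tert-butyldimethylsilyl)oxy]-1-[4-(methoxymethoxy)phenyl]propan-1-ol F2. The same palladium etherification, now on a substrate that can neither fragment nor epimerise, should give tert-butyl{[(2S,3R)-5-chloro-2-[4-(methoxymethoxy)phenyl]-2,3-dihydro-1-benzofuran-3-yl]methoxy}dimethylsilane F3; since F2 tolerates heat and base, a CuI/phenanthroline Ullmann etherification is also open here if β-hydride elimination is the problem. Bu4NF in THF frees [(2S,3R)-5-chloro-2-[4-(methoxymethoxy)phenyl]-2,3-dihydro-1-benzofuran-3-yl]methanol F4. TEMPO/PhI(OAc)2 in aqueous MeCN oxidises it to (2S,3S)-5-chloro-2-[4-(methoxymethoxy)phenyl]-2,3-dihydro-1-benzofuran-3-carboxylic acid F5. Amide coupling with MeNH(OMe)·HCl (EDC·HCl, HOBt, i-Pr2NEt, CH2Cl2) brings the material back to the route at 11.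

**Step 10.** The most likely failure is slow oxidative addition into the electron-rich C5–Cl bond. At the temperature then needed, the amine base can enolise C3 (epimerisation, or ring opening by β-elimination), and the acid- and heat-sensitive allylic alcohol 19 can isomerise or decompose. β-Hydride elimination toward the benzylic side would also give an allylic alcohol in place of the ketone. The fallback reverses the polarity of the coupling and sets out from 16. Miyaura borylation (Pd2(dba)3, XPhos, B2pin2, KOAc, dioxane, 100 °C) gives [2,4-bis(methoxymethoxy)phenyl][(2S,3S)-2-[4-(methoxymethoxy)phenyl]-5-(4,4,5,5-tetramethyl-1,3,2-dioxaborolan-2-yl)-2,3-dihydro-1-benzofuran-3-yl]methanone F6. Alcohol 19 is oxidised with MnO2 in CH2Cl2 to 1-[2,4-bis(methoxymethoxy)phenyl]prop-2-en-1-one F7. A rhodium-catalysed Hayashi–Miyaura conjugate addition of F6 to F7 ([Rh(OH)(cod)]2, dioxane/H2O, 40 °C, no added base) gives the saturated ketone and returns to the route at 21.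

**Step 8.** The most likely failure is deprotonation at C3 in place of addition. The amide carbonyl is flanked by ring A and by C2 with ring B, and the nucleophile is ortho-substituted, so addition is slow while C3–H is acidic; the result would be recovered or epimerised amide, or ring-opened material. The fallback goes through a more electrophilic carbonyl and sets out from 11. i-Bu2AlH in THF at −78 °C gives (2S,3S)-5-chloro-2-[4-(methoxymethoxy)phenyl]-2,3-dihydro-1-benzofuran-3-carbaldehyde F8. Reagent 14 adds to it at −78 °C to give [2,4-bis(methoxymethoxy)phenyl][(2S,3R)-5-chloro-2-[4-(methoxymethoxy)phenyl]-2,3-dihydro-1-benzofuran-3-yl]methanol F9 as a mixture of carbinol epimers. Dess–Martin periodinane with NaHCO3 in CH2Cl2 oxidises both epimers to the same ketone and returns to the route at 16.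

**Step 4.** The most likely failure is retro-aldol cleavage of the aluminium aldolate, or attack at the ring carbonyl of the oxazolidinone, because the alpha-aryl group stabilises the enolate leaving group and hinders the exocyclic carbonyl. The fallback separates cleavage from amide formation and sets out from 9. LiOH/H2O2 in THF/H2O at 0 °C gives (2S,3S)-2-(2-bromo-5-chlorophenyl)-3-hydroxy-3-[4-(methoxymethoxy)phenyl]propanoic acid F10 and recovered 2. Coupling of F10 with MeNH(OMe)·HCl (EDC·HCl, HOBt, N-methylmorpholine, CH2Cl2, 0 °C) returns to the route at 10.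

**Step 11.** The most likely failure comes once the ring B phenol is free: acid-assisted heterolysis of C2–O1 through a para-quinone-methide-like cation. This would epimerise C2 and, together with enolisation at C3, erode enantiomeric purity; reclosure through the ortho hydroxyl of ring C to a chromanone isomer is also possible. The fallback avoids protic acid and sets out from 21. TMSOTf with 2,2'-bipyridyl in CH2Cl2 at 0 °C exchanges the aryl methoxymethyl ethers for silyl ethers, giving 1-[2,4-bis(trimethylsilyloxy)phenyl]-3-[(2S,3S)-3-[2,4-bis(trimethylsilyloxy)benzoyl]-2-[4-(trimethylsilyloxy)phenyl]-2,3-dihydro-1-benzofuran-5-yl]propan-1-one F11. The weak base makes silyl enol ether formation at C3 unlikely. Hydrolysis with water in THF at neutral pH gives 22.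

## Further compounds

F1 | step 5 | (1S,2R)-2-(2-bromo-5-chlorophenyl)-1-[4-(methoxymethoxy)phenyl]propane-1,3-diol | Clc1ccc(Br)c(c1)[C@H](CO)[C@@H](c1ccc(OCOC)cc1)O
F2 | step 5 | (1S,2R)-2-(2-bromo-5-chlorophenyl)-3-[(tert-butyldimethylsilyl)oxy]-1-[4-(methoxymethoxy)phenyl]propan-1-ol | Clc1ccc(Br)c(c1)[C@H](CO[Si](C)(C)C(C)(C)C)[C@@H](c1ccc(OCOC)cc1)O
F3 | step 5 | tert-butyl{[(2S,3R)-5-chloro-2-[4-(methoxymethoxy)phenyl]-2,3-dihydro-1-benzofuran-3-yl]methoxy}dimethylsilane | Clc1ccc2c(c1)[C@H](CO[Si](C)(C)C(C)(C)C)[C@@H](c1ccc(OCOC)cc1)O2
F4 | step 5 | [(2S,3R)-5-chloro-2-[4-(methoxymethoxy)phenyl]-2,3-dihydro-1-benzofuran-3-yl]methanol | Clc1ccc2c(c1)[C@H](CO)[C@@H](c1ccc(OCOC)cc1)O2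
F5 | step 5 | (2S,3S)-5-chloro-2-[4-(methoxymethoxy)phenyl]-2,3-dihydro-1-benzofuran-3-carboxylic acid | Clc1ccc2c(c1)[C@H](C(=O)O)[C@@H](c1ccc(OCOC)cc1)O2
F6 | step 10 | [2,4-bis(methoxymethoxy)phenyl][(2S,3S)-2-[4-(methoxymethoxy)phenyl]-5-(4,4,5,5-tetramethyl-1,3,2-dioxaborolan-2-yl)-2,3-dihydro-1-benzofuran-3-yl]methanone | CC1(C)OB(OC1(C)C)c1ccc2c(c1)[C@H](C(=O)c1ccc(OCOC)cc1OCOC)[C@@H](c1ccc(OCOC)cc1)O2
F7 | step 10 | 1-[2,4-bis(methoxymethoxy)phenyl]prop-2-en-1-one | C=CC(=O)c1ccc(OCOC)cc1OCOC
F8 | step 8 | (2S,3S)-5-chloro-2-[4-(methoxymethoxy)phenyl]-2,3-dihydro-1-benzofuran-3-carbaldehyde | Clc1ccc2c(c1)[C@H](C=O)[C@@H](c1ccc(OCOC)cc1)O2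
F9 | step 8 | [2,4-bis(methoxymethoxy)phenyl][(2S,3R)-5-chloro-2-[4-(methoxymethoxy)phenyl]-2,3-dihydro-1-benzofuran-3-yl]methanol (mixture of carbinol epimers) | Clc1ccc2c(c1)[C@H](C(O)c1ccc(OCOC)cc1OCOC)[C@@H](c1ccc(OCOC)cc1)O2
F10 | step 4 | (2S,3S)-2-(2-bromo-5-chlorophenyl)-3-hydroxy-3-[4-(methoxymethoxy)phenyl]propanoic acid | Clc1ccc(Br)c(c1)[C@H](C(=O)O)[C@@H](c1ccc(OCOC)cc1)O
F11 | step 11 | 1-[2,4-bis(trimethylsilyloxy)phenyl]-3-[(2S,3S)-3-[2,4-bis(trimethylsilyloxy)benzoyl]-2-[4-(trimethylsilyloxy)phenyl]-2,3-dihydro-1-benzofuran-5-yl]propan-1-one | O=C(CCc1ccc2c(c1)[C@H](C(=O)c1ccc(O[Si](C)(C)C)cc1O[Si](C)(C)C)[C@@H](c1ccc(O[Si](C)(C)C)cc1)O2)c1ccc(O[Si](C)(C)C)cc1O[Si](C)(C)C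
A1 | alternative 1 | 4-[(2S,3S)-3-(2,4-dihydroxybenzoyl)-5-[3-(2,4-dihydroxyphenyl)-3-oxopropyl]-2,3-dihydro-1-benzofuran-2-yl]phenyl 2,2-dimethylpropanoate | O=C(CCc1ccc2c(c1)[C@H](C(=O)c1ccc(O)cc1O)[C@@H](c1ccc(OC(=O)C(C)(C)C)cc1)O2)c1ccc(O)cc1O
A2 | alternative 1 | (2S,3S)-5-(2-carboxyethyl)-2-[4-(2,2-dimethylpropanoyloxy)phenyl]-2,3-dihydro-1-benzofuran-3-carboxylic acid | OC(=O)CCc1ccc2c(c1)[C@H](C(=O)O)[C@@H](c1ccc(OC(=O)C(C)(C)C)cc1)O2
A3 | alternative 1 | resorcinol (benzene-1,3-diol) | Oc1cccc(O)c1
A4 | alternative 2 | (2S,3S)-5-bromo-3-[2,4-bis(tert-butyldimethylsilyloxy)benzoyl]-2-[4-(tert-butyldimethylsilyloxy)phenyl]-2,3-dihydro-1-benzofuran | Brc1ccc2c(c1)[C@H](C(=O)c1ccc(O[Si](C)(C)C(C)(C)C)cc1O[Si](C)(C)C(C)(C)C)[C@@H](c1ccc(O[Si](C)(C)C(C)(C)C)cc1)O2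
A5 | alternative 2 | 1-[2,4-bis(tert-butyldimethylsilyloxy)phenyl]-2-{5-bromo-2-[4-(tert-butyldimethylsilyloxy)benzyloxy]phenyl}-2-diazoethan-1-one | [N-]=[N+]=C(C(=O)c1ccc(O[Si](C)(C)C(C)(C)C)cc1O[Si](C)(C)C(C)(C)C)c1cc(Br)ccc1OCc1ccc(O[Si](C)(C)C(C)(C)C)cc1
A6 | alternative 3 | 1-[2,4-bis(methoxymethoxy)phenyl]-3-[(2S,3S)-3-[2,4-bis(methoxymethoxy)benzoyl]-2-(4-hydroxyphenyl)-2,3-dihydro-1-benzofuran-5-yl]propan-1-one | O=C(CCc1ccc2c(c1)[C@H](C(=O)c1ccc(OCOC)cc1OCOC)[C@@H](c1ccc(O)cc1)O2)c1ccc(OCOC)cc1OCOC
A7 | alternative 3 | 2-{5-[3-(2,4-bis(methoxymethoxy)phenyl)-3-oxopropyl]-2-hydroxyphenyl}-1-[2,4-bis(methoxymethoxy)phenyl]-3-(4-hydroxyphenyl)prop-2-en-1-one (alkene geometry undefined) | O=C(CCc1ccc(O)c(c1)C(=Cc1ccc(O)cc1)C(=O)c1ccc(OCOC)cc1OCOC)c1ccc(OCOC)cc1OCOC
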